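(Readings and results are calculated with made-up constants; scatter was added.)

Begin with the constants: no rate constant is given, so look for a quantity that holds still in the east run and freeze it.

in all of them: gas 28 mM (held)

|  | left-handed substrate | right-handed substrate | remark | time |
|---|---|---|---|---|
| east | 1.1 M | 1.1 M | run made earlier |  |
| flask | 0.74 M | 0.74 M |  | 1.5 h |

- east (time / min: left-handed product / %, right-handed product / %): 1.33: 2.3, 0; 3.00: 5.6, 0.2; 8.00: 15.2, 0.3; 20.0: 34.1, 1.1

(readings scatter by 0.3 percentage points)

- coupling partner is single-handed; left-handed substrate and right-handed substrate are mirror images of each other, charged as a racemate, each of them at the stated concentration
- at the start none of the gas is in solution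
- an excess is the difference of the two amounts in percent of their sum
- an excess is below zero if the other one leads
- the handed part of coupling partner does not stay in what it makes, so the products of the two hands are mirror images too

- left-handed product and right-handed product together, in percent of the left-handed substrate and right-handed substrate charged together, at 1.5 h
- excess of left-handed product over right-handed product in the product at 1.5 h
- whether the exchange between left-handed substrate and right-handed substrate keeps pace with the reaction: how far the product's excess at 1.5 h gets from its value without exchange to its value with instant exchange (above 80% keeps pace, below 20% hardly takes part, else lags behind)

The east run holds an oddity. Without exchange, take the left-handed substrate as its share of the charge minus the left-handed product. Its average amount from 8.00 min to 20.0 min is then a fraction 0.598 of its average amount up to 8.00 min. Yet the left-handed product's average rate over that stretch is still a fraction 0.829 of its rate up to 8.00 min, well above what that hand's fall suggests. Clear this up by treating both substrates as one pool: the same average of what remains of the pool is a fraction 0.809, much nearer the rate. So read the east run as exchange feeding the right-handed substrate into the left-handed side, a dynamic kinetic resolution.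

Now freeze the product's excess and call it the frozen excess, the excess of left-handed product over right-handed product in what has formed so far: 93.8% at the last reading, which carries the scatter of 0.3 percentage points on a right-handed reading of 1.1%. Expect about that in the flask.

The forecast gives 82% (60% to 90%) of product at 93% excess (85% to 96%), and says the exchange keeps pace: “so exchange looks fast”. With the frozen excess, that yield puts 79.4% of the charge into left-handed product, more than the 50.0% charged as left-handed substrate.

The flask gives 89.9% at 94.9% excess, and the exchange, at 95% of the way, keeps pace.

    coupling partner + left-handed substrate → left-handed product (k = 2.60 M⁻¹ min⁻¹)
    coupling partner + right-handed substrate → right-handed product (k = 0.0560 M⁻¹ min⁻¹)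
    left-handed substrate ⇌ achiral form (K = 0.330, k = 0.270 min⁻¹)
    right-handed substrate ⇌ achiral form (K = 0.330, k = 0.270 min⁻¹)
    gas ⇌ coupling partner, rate k5*(csat - [coupling partner]) (kL = 5.30 min⁻¹)
    2 coupling partner → self-condensation product (k = 0.600 M⁻¹ min⁻¹)

The flask's excess already stood at 95.2% after 0.150 h. Split the flask's total by the frozen excess: the right-handed product comes to 2.79% of the charge, and the flask holds 2.31% after 1.50 h.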